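**Retrosynthetic overview**

- The last bond made is ring A carbon–CH2 (the bridge): reductive Knoevenagel alkylation joins the enolised 2-butanoyl-4,4-dimethyl triketone (ring A) to a ring B aldehyde whose formyl carbon sits on C1'.
- Ring B is numbered C1' (bridge carbon), C2' (methyl), C3' (butanoyl), C4' (oxygen), C5' (methyl), C6' (oxygen). The strategy rests on the vicinal C2' methyl / C3' butanoyl pair with the C4' oxygen beside C3'. Both groups are installed in one flask across a C2'–C3' aryne: methyllithium adds at C2' and the acyl group is trapped at C3'.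
- The aryne precursor carries chlorine at C2', the only ring hydrogen at C3', and C1' masked as a dioxolane. It is made from 1,3-dimethoxy-2-methylbenzene by sterically directed borylation–chlorination, formylation at either of two equivalent positions, and acetalisation.
- Ring A comes from 2,4,6-trihydroxybutyrophenone by dearomatising gem-dimethylation. No ring is formed in the route; both rings are carried through from commercial arenes.

Key step: step 4

Remark: ring A of the target is written as the enol tautomer of the given SMILES; the enol forms of the β-triketone interconvert freely, so no step has to set a particular tautomer.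

**Step 1**
Reactants: 1 1,3-dimethoxy-2-methylbenzene
Product: 3 5-chloro-1,3-dimethoxy-2-methylbenzene, via aryl pinacol boronate 2 (not isolated)
Conditions: [Ir(OMe)(cod)]2 (cat.), 4,4'-di-tert-butyl-2,2'-bipyridine (cat.), B2pin2 (1 equiv), THF, 80 °C; then CuCl2 (3 equiv), MeOH/H2O, 80 °C
Reagents that add atoms: bis(pinacolato)diboron (boron of intermediate 2), CC1(C)OB(OC1(C)C)B1OC(C)(C)C(C)(C)O1; copper dichloride, Cl[Cu]Cl
Why: Iridium-catalysed C–H borylation is sterically controlled and should take the only ring C–H with no ortho substituent (para to the methyl group), and CuCl2 then exchanges the boronate for chlorine (one-pot borylation–chlorodeboronation), which places chlorine meta to both methoxy groups where electrophilic chlorination cannot.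

**Step 2**
Reactants: 3 5-chloro-1,3-dimethoxy-2-methylbenzene
Product: 4 6-chloro-2,4-dimethoxy-3-methylbenzaldehyde
Conditions: Cl2CHOMe, TiCl4, CH2Cl2, −10 → 0 °C; then H2O
Reagents that add atoms: dichloromethyl methyl ether, COC(Cl)Cl; water, O
Why: Rieche formylation; the two free ring positions of 3 are equivalent by symmetry and each is ortho to one methoxy group and para to the other, so only the required aldehyde can form.

**Step 3**
Reactants: 4 6-chloro-2,4-dimethoxy-3-methylbenzaldehyde
Product: 5 2-(6-chloro-2,4-dimethoxy-3-methylphenyl)-1,3-dioxolane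
Conditions: HOCH2CH2OH, p-TsOH (cat.), toluene, reflux, Dean–Stark
Reagents that add atoms: ethane-1,2-diol, OCCO
Why: Acid-catalysed acetalisation with azeotropic removal of water masks the formyl group against LiTMP and MeLi and places lithium-coordinating oxygen atoms next to C2'.

**Step 4**
Reactants: 5 2-(6-chloro-2,4-dimethoxy-3-methylphenyl)-1,3-dioxolane; 6 methyllithium; 7 N-methoxy-N-methylbutanamide
Product: 12 1-[3-(1,3-dioxolan-2-yl)-4,6-dimethoxy-2,5-dimethylphenyl]butan-1-one, via chloro aryllithium 8 (not isolated), via aryne 9 (not isolated), via methylated aryllithium 10 (not isolated), via lithium hemiaminal alkoxide 11 (not isolated)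
Conditions: LiTMP (lithium 2,2,6,6-tetramethylpiperidide, 1.2 equiv), THF, −78 °C; MeLi (3 equiv), −78 → 0 °C; then amide 7 (6 equiv), −78 → 0 °C; then H2O
Reagents that add atoms: methyllithium 6, [Li]C; N-methoxy-N-methylbutanamide 7, CCCC(=O)N(C)OC; LiTMP (lithium of intermediate 8), [Li]N1C(C)(C)CCCC1(C)C
Why: LiTMP should remove the only ring hydrogen (C3'–H, acidified by the flanking C2' chlorine and C4' methoxy group) to give aryllithium 8, which loses LiCl on warming to the C2'–C3' aryne 9; MeLi adds at C2' to give aryllithium 10, and 10 adds to amide 7 to give the chelated tetrahedral adduct 11, which releases ketone 12 only on aqueous quench. The closest known reaction type is the tandem alkyllithium addition–electrophile trapping of 3-alkoxyarynes generated from ortho-lithiated haloanisoles, joined to a Weinreb ketone synthesis. No ring is closed and no stereocentre is formed. The step needs methyl at C2' and the acyl group at C3': the σ-withdrawing C4' methoxy group polarises the aryne so that the nucleophile attacks the distal carbon C2' and the carbanion develops at C3' beside oxygen, where it is stabilised inductively and by lithium chelation, and coordination of MeLi to the dioxolane oxygens on C1' directs it to the same carbon. MeLi is kept in excess so that it, rather than aryllithium 10 or LiTMP, captures the aryne, and amide 7 is used in excess to consume the surplus MeLi and LiTMP.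

**Step 5**
Reactants: 12 1-[3-(1,3-dioxolan-2-yl)-4,6-dimethoxy-2,5-dimethylphenyl]butan-1-one
Product: 13 3-butanoyl-4,6-dimethoxy-2,5-dimethylbenzaldehyde
Conditions: 1 M HCl, THF, rt
Reagents that add atoms: water, O
Why: Acid-catalysed acetal hydrolysis should free the formyl group, while the aryl methyl ethers and the aryl ketone are inert to dilute aqueous acid.

**Step 6**
Reactants: 13 3-butanoyl-4,6-dimethoxy-2,5-dimethylbenzaldehyde
Product: 14 3-butanoyl-4,6-dihydroxy-2,5-dimethylbenzaldehyde
Conditions: BCl3 (excess), CH2Cl2, −78 → 0 °C; then H2O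
Reagents that add atoms: none
Why: BCl3 cleaves aryl methyl ethers ortho to a carbonyl group through a six-membered boron chelate; the C6' methoxy group is ortho to the formyl group and the C4' methoxy group is ortho to the butanoyl group, so both should be cleaved while the carbonyl groups stay intact.

**Step 7**
Reactants: 15 1-(2,4,6-trihydroxyphenyl)butan-1-one (2,4,6-trihydroxybutyrophenone)
Product: 16 2-butanoyl-3,5-dihydroxy-4,4-dimethylcyclohexa-2,5-dien-1-one
Conditions: NaOMe (3 equiv), MeI (2.2 equiv), MeOH, 0 °C → rt
Reagents that add atoms: iodomethane, CI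
Why: Dearomatising double C-methylation of the acylphloroglucinol phenoxide at one ring carbon should give the gem-dimethyl enolised triketone, with limited MeI holding back the tri- and tetramethylated congeners, which are removed by chromatography.

**Step 8**
Reactants: 14 3-butanoyl-4,6-dihydroxy-2,5-dimethylbenzaldehyde; 16 2-butanoyl-3,5-dihydroxy-4,4-dimethylcyclohexa-2,5-dien-1-one
Product: 18 2-butanoyl-6-[(3-butanoyl-4,6-dihydroxy-2,5-dimethylphenyl)methyl]-3,5-dihydroxy-4,4-dimethylcyclohexa-2,5-dien-1-one, via alkylidene triketone 17 (not isolated)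
Conditions: diethyl 2,6-dimethyl-1,4-dihydropyridine-3,5-dicarboxylate (Hantzsch ester, 1.2 equiv), L-proline (cat.), CH2Cl2, rt
Reagents that add atoms: none
Why: Organocatalytic reductive Knoevenagel alkylation: the only ring C–H of 16, which lies between two enolised carbonyl groups, condenses with the aldehyde to give the quinone-methide-like alkylidene 17, and this is reduced in situ by conjugate hydride transfer from the Hantzsch ester, forming the C1'–CH2–ring A link without touching either ketone.

**Compound list**

1 | 1,3-dimethoxy-2-methylbenzene | COc1cccc(OC)c1C | starting material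
2 | 2-(3,5-dimethoxy-4-methylphenyl)-4,4,5,5-tetramethyl-1,3,2-dioxaborolane | COc1cc(B2OC(C)(C)C(C)(C)O2)cc(OC)c1C | intermediate (not isolated)
3 | 5-chloro-1,3-dimethoxy-2-methylbenzene | COc1cc(Cl)cc(OC)c1C | intermediate
4 | 6-chloro-2,4-dimethoxy-3-methylbenzaldehyde | O=Cc1c(Cl)cc(OC)c(C)c1OC | intermediate
5 | 2-(6-chloro-2,4-dimethoxy-3-methylphenyl)-1,3-dioxolane | Clc1cc(OC)c(C)c(OC)c1C1OCCO1 | intermediate
6 | methyllithium | [Li]C | starting material
7 | N-methoxy-N-methylbutanamide | CCCC(=O)N(C)OC | starting material
8 | [2-chloro-3-(1,3-dioxolan-2-yl)-4,6-dimethoxy-5-methylphenyl]lithium | [Li]c1c(Cl)c(C2OCCO2)c(OC)c(C)c1OC | intermediate (not isolated)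
9 | 2-(5,6-didehydro-2,4-dimethoxy-3-methylphenyl)-1,3-dioxolane (C2'–C3' aryne) | COC1=C(C)C(OC)=C(C2OCCO2)C#C1 | intermediate (not isolated)
10 | [3-(1,3-dioxolan-2-yl)-4,6-dimethoxy-2,5-dimethylphenyl]lithium | [Li]c1c(C)c(C2OCCO2)c(OC)c(C)c1OC | intermediate (not isolated)
11 | lithium 1-[3-(1,3-dioxolan-2-yl)-4,6-dimethoxy-2,5-dimethylphenyl]-1-[methoxy(methyl)amino]butan-1-olate | CCCC(O[Li])(N(C)OC)c1c(C)c(C2OCCO2)c(OC)c(C)c1OC | intermediate (not isolated)
12 | 1-[3-(1,3-dioxolan-2-yl)-4,6-dimethoxy-2,5-dimethylphenyl]butan-1-one | CCCC(=O)c1c(C)c(C2OCCO2)c(OC)c(C)c1OC | intermediate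
13 | 3-butanoyl-4,6-dimethoxy-2,5-dimethylbenzaldehyde | CCCC(=O)c1c(C)c(C=O)c(OC)c(C)c1OC | intermediate
14 | 3-butanoyl-4,6-dihydroxy-2,5-dimethylbenzaldehyde | CCCC(=O)c1c(C)c(C=O)c(O)c(C)c1O | intermediate
15 | 1-(2,4,6-trihydroxyphenyl)butan-1-one | CCCC(=O)c1c(O)cc(O)cc1O | starting material
16 | 2-butanoyl-3,5-dihydroxy-4,4-dimethylcyclohexa-2,5-dien-1-one | CCCC(=O)C1=C(O)C(C)(C)C(O)=CC1=O | intermediate
17 | 2-butanoyl-6-[(3-butanoyl-4,6-dihydroxy-2,5-dimethylphenyl)methylidene]-3-hydroxy-4,4-dimethylcyclohex-2-ene-1,5-dione | CCCC(=O)C1=C(O)C(C)(C)C(=O)C(=Cc2c(C)c(C(=O)CCC)c(O)c(C)c2O)C1=O | intermediate (not isolated)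
18 | 2-butanoyl-6-[(3-butanoyl-4,6-dihydroxy-2,5-dimethylphenyl)methyl]-3,5-dihydroxy-4,4-dimethylcyclohexa-2,5-dien-1-one | CCCC(=O)C1=C(O)C(C)(C)C(O)=C(Cc2c(C)c(C(=O)CCC)c(O)c(C)c2O)C1=O | target

**Step count**

Total steps: 8. Longest linear sequence: 7 (steps 1, 2, 3, 4, 5, 6, 8); step 7 is the one-step side branch to ring A.

**Steps most likely to fail**

Step 4. The one-flask aryne sequence may break down in three ways: methyllithium may add at C3' instead of C2'; aryllithium 10 may be quenched by proton transfer from the liberated tetramethylpiperidine or from the α-position of the amide instead of being acylated; or the dioxolane may fragment under the strong base. The fallback sets out from compound 3 and returns at compound 13, building ring B by classical substitution chemistry. Kumada coupling of 3 with MeMgBr under NiCl2(dppp) catalysis in THF should give 1,3-dimethoxy-2,5-dimethylbenzene F1. Friedel–Crafts acylation with butanoyl chloride and AlCl3 in CH2Cl2 at 0 °C, at either of its two equivalent ring positions, should give 1-(2,4-dimethoxy-3,6-dimethylphenyl)butan-1-one F2. Rieche formylation (Cl2CHOMe, TiCl4) at the last free position, which is ortho and para to the two methoxy groups and meta to the ketone, should then give aldehyde 13, bypassing compounds 4, 5 and 12.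

Step 8. Condensation may be slow at the doubly ortho-substituted, hydroxyl-deactivated aldehyde, and alkylidene 17 may be captured by a second molecule of 16 or cyclise through the C6' hydroxyl group before hydride transfer. The fallback sets out from compound 14 and returns at compound 18. NaBH4 in THF/MeOH at 0 °C should reduce the formyl group in preference to the flanked, chelated ketone and give 1-[4,6-dihydroxy-3-(hydroxymethyl)-2,5-dimethylphenyl]butan-1-one F3. Warming this benzylic alcohol with 16 in toluene should expel water to the quinone methide 4-butanoyl-3-hydroxy-2,5-dimethyl-6-methylidenecyclohexa-2,4-dien-1-one F4, and conjugate addition of the enol carbon of 16 to it should give 18 directly, with no reduction step.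

Step 6. Cleavage of the two flanked methyl ethers may be incomplete, or the Lewis acid may promote condensation at the free aldehyde. The fallback sets out from compound 13 and returns at compound 18 by exchanging the order of deprotection and coupling. Reductive Knoevenagel alkylation of 16 with the dimethyl ether aldehyde 13 (Hantzsch ester, L-proline, CH2Cl2) should pass through 2-butanoyl-6-[(3-butanoyl-4,6-dimethoxy-2,5-dimethylphenyl)methylidene]-3-hydroxy-4,4-dimethylcyclohex-2-ene-1,5-dione F5 to 2-butanoyl-6-[(3-butanoyl-4,6-dimethoxy-2,5-dimethylphenyl)methyl]-3,5-dihydroxy-4,4-dimethylcyclohexa-2,5-dien-1-one F6. BBr3 in CH2Cl2 at −78 → 0 °C should then cleave both aryl methyl ethers to give 18, so that no free aldehyde is exposed to the Lewis acid.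

**Further compounds**

F1 | step 4 | 1,3-dimethoxy-2,5-dimethylbenzene | COc1cc(C)cc(OC)c1C
F2 | step 4 | 1-(2,4-dimethoxy-3,6-dimethylphenyl)butan-1-one | CCCC(=O)c1c(C)cc(OC)c(C)c1OC
F3 | step 8 | 1-[4,6-dihydroxy-3-(hydroxymethyl)-2,5-dimethylphenyl]butan-1-one | CCCC(=O)c1c(C)c(CO)c(O)c(C)c1O
F4 | step 8 | 4-butanoyl-3-hydroxy-2,5-dimethyl-6-methylidenecyclohexa-2,4-dien-1-one | C=C1C(C)=C(C(=O)CCC)C(O)=C(C)C1=O
F5 | step 6 | 2-butanoyl-6-[(3-butanoyl-4,6-dimethoxy-2,5-dimethylphenyl)methylidene]-3-hydroxy-4,4-dimethylcyclohex-2-ene-1,5-dione | CCCC(=O)C1=C(O)C(C)(C)C(=O)C(=Cc2c(C)c(C(=O)CCC)c(OC)c(C)c2OC)C1=O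
F6 | step 6 | 2-butanoyl-6-[(3-butanoyl-4,6-dimethoxy-2,5-dimethylphenyl)methyl]-3,5-dihydroxy-4,4-dimethylcyclohexa-2,5-dien-1-one | CCCC(=O)C1=C(O)C(C)(C)C(O)=C(Cc2c(C)c(C(=O)CCC)c(OC)c(C)c2OC)C1=O
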